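**Plan**

- Numbering: pyran O1, C2 (CMe2), C3 (Br), C4, C5, C6 (Me); cyclohexane C1' (on C5), C3' (Br), C4' (Cl, Me). The feature used is the enol ether O1–C6(CH3)=C5 of the pyran ring: it is the Markovnikov adduct of the C2 tertiary hydroxyl to an ethynyl group on C5, once the C=C bond has moved into the ring.
- Cuts, in order: O1–C6 (pyran opened to a bromohydrin alkynol); both C2–CH3 bonds (ester plus MeMgBr); C3–Br (from C3–OH with inversion); C6–CH3 (aldehyde-to-alkyne homologation); C3–C4 (glyoxylate–ene reaction at the isopropenyl group of limonene); C3'–Br and C4'–Cl (from the ring epoxide).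
- Forward: the cyclohexane of (S)-limonene receives its halogens first, the chain is then grown from the isopropenyl group (ene reaction, hydroboration, alkynylation, bromide, methyl addition), and the pyran, the only ring made, is closed last.
- Stereochemistry: C1' from (S)-limonene; C3' and C4' from the cis epoxide by two stereospecific anti openings (bromide, then 1,2-bromine shift with chloride capture); C3 from the (S)-BINOL–titanium ene reaction followed by one SN2 inversion; C5 of the alkynol is left uncontrolled because the last step makes it trigonal.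

Key step: step 13

Remark: C1' of the target is (S) and corresponds to C4 of limonene with the same ligand priorities, so (S)-(−)-limonene is the enantiomer required. A direct bromochlorination of the ring alkene is expected to give mainly the trans-diaxial adduct (Br anti, Cl syn to the side chain), the wrong diastereomer, so the ring halogens are installed stepwise through the cis epoxide.

**Route**

Step 1
Reactants: 1 (S)-(−)-limonene
Product: 2 (4S)-limonene 1,2-oxide (cis and trans ring-fusion diastereomers)
Conditions: m-CPBA (1.0 equiv), CH2Cl2, 0 °C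
Reagents that add atoms: m-CPBA (3-chloroperbenzoic acid), O=C(OO)c1cccc(Cl)c1
Why: Prilezhaev epoxidation: the peracid should oxidise the electron-richer trisubstituted ring alkene in preference to the isopropenyl group, with no useful facial bias, so both ring-fusion diastereomers are expected and are sorted in step 2.

Step 2
Reactants: 2 (4S)-limonene 1,2-oxide (cis and trans)
Product: 3 cis-(4S)-limonene 1,2-oxide, (1S,2R,4S)-1,2-epoxy-p-menth-8-ene (oxirane oxygen anti to the isopropenyl group)
Conditions: pyrrolidine, H2O, reflux; then distillation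
Reagents that add atoms: none
Why: Kinetic separation by epoxide aminolysis: only the trans epoxide offers the amine a trans-diaxial SN2 opening at the secondary carbon, whereas the cis epoxide would have to be attacked at its tertiary carbon and should be recovered unchanged.

Step 3
Reactants: 3 cis-(4S)-limonene 1,2-oxide
Product: 4 (1R,2R,5S)-2-bromo-2-methyl-5-(prop-1-en-2-yl)cyclohexan-1-ol (tertiary Br axial and syn to isopropenyl; secondary OH axial)
Conditions: LiBr, AcOH, THF, 0 °C
Reagents that add atoms: lithium bromide, [Li+].[Br-]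
Why: Acid-assisted halohydrin formation by epoxide opening: in the cis epoxide Markovnikov polarisation and trans-diaxial opening both direct bromide to the tertiary carbon, which it attacks with inversion, leaving the secondary hydroxyl axial and antiperiplanar to the new C–Br bond.

Step 4
Reactants: 4 (1R,2R,5S)-2-bromo-2-methyl-5-(prop-1-en-2-yl)cyclohexan-1-ol
Product: 6 (1S,2S,4S)-2-bromo-1-chloro-1-methyl-4-(prop-1-en-2-yl)cyclohexane (Br, Cl and isopropenyl all equatorial), via chlorosulfite ester 5 (not isolated)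
Conditions: SOCl2, pyridine, CH2Cl2, −20 → 0 °C
Reagents that add atoms: thionyl chloride, O=S(Cl)Cl
Why: Deoxychlorination with neighbouring-group participation: the axial chlorosulfite is expelled by the antiperiplanar bromine, which moves to the secondary carbon with inversion and forms the bromonium ion on the isopropenyl face, and chloride opens this ion anti at the tertiary carbon (Markovnikov bias outweighing the small cost of the half-chair with the side chain pseudo-axial), which sets C3' and C4' with Br and Cl trans and both equatorial.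

Step 5
Reactants: 6 (1S,2S,4S)-2-bromo-1-chloro-1-methyl-4-(prop-1-en-2-yl)cyclohexane; 7 ethyl glyoxylate
Product: 8 ethyl (2S)-4-[(1S,3S,4S)-3-bromo-4-chloro-4-methylcyclohexyl]-2-hydroxypent-4-enoate
Conditions: 7 (freshly distilled), (S)-BINOL (10 mol %), (i-PrO)2TiCl2 (10 mol %), 4 Å MS, CH2Cl2, −30 °C
Reagents that add atoms: none
Why: Catalytic asymmetric carbonyl–ene (glyoxylate–ene) reaction: the only alkene left, a 1,1-disubstituted one, should transfer a methyl hydrogen to the titanium-bound glyoxylate, and the (S)-BINOL complex is expected to set the (2S) carbinol by catalyst control because the ring stereocentres are remote.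

Step 6
Reactants: 8 ethyl (2S)-4-[(1S,3S,4S)-3-bromo-4-chloro-4-methylcyclohexyl]-2-hydroxypent-4-enoate
Product: 9 ethyl (2S)-4-[(1S,3S,4S)-3-bromo-4-chloro-4-methylcyclohexyl]-2-[(tert-butyldimethylsilyl)oxy]pent-4-enoate
Conditions: TBSCl, imidazole, DMF, 23 °C
Reagents that add atoms: tert-butyldimethylsilyl chloride, CC(C)(C)[Si](C)(C)Cl
Why: Standard silylation of a secondary alcohol, which keeps the hydroxyl out of the hydroboration, oxidation and alkynylation steps.

Step 7
Reactants: 9 ethyl (2S)-4-[(1S,3S,4S)-3-bromo-4-chloro-4-methylcyclohexyl]-2-[(tert-butyldimethylsilyl)oxy]pent-4-enoate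
Product: 11 ethyl (2S)-4-[(1S,3S,4S)-3-bromo-4-chloro-4-methylcyclohexyl]-2-[(tert-butyldimethylsilyl)oxy]-5-hydroxypentanoate (C4 epimers), via B-alkyl-9-BBN adduct 10 (not isolated)
Conditions: 9-BBN, THF, 0 → 23 °C; then H2O2, aq NaOAc, 0 °C
Reagents that add atoms: hydrogen peroxide, OO
Why: Hydroboration–oxidation: 9-BBN should add anti-Markovnikov to the 1,1-disubstituted alkene without reducing the ester, buffered peroxide spares ester, silyl ether and halides, and the new stereocentre (chain C4) is formed without control, which is acceptable because it becomes trigonal in step 13.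

Step 8
Reactants: 11 ethyl (2S)-4-[(1S,3S,4S)-3-bromo-4-chloro-4-methylcyclohexyl]-2-[(tert-butyldimethylsilyl)oxy]-5-hydroxypentanoate
Product: 12 ethyl (2S)-4-[(1S,3S,4S)-3-bromo-4-chloro-4-methylcyclohexyl]-2-[(tert-butyldimethylsilyl)oxy]-5-oxopentanoate (C4 epimers)
Conditions: DMP, CH2Cl2, 0 → 23 °C
Reagents that add atoms: none
Why: Dess–Martin oxidation of the primary alcohol under near-neutral conditions, run on the crude alcohol so that the δ-hydroxy ester has no time to lactonise.

Step 9
Reactants: 12 ethyl (2S)-4-[(1S,3S,4S)-3-bromo-4-chloro-4-methylcyclohexyl]-2-[(tert-butyldimethylsilyl)oxy]-5-oxopentanoate; 13 dimethyl (1-diazo-2-oxopropyl)phosphonate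
Product: 14 ethyl (2S)-4-[(1S,3S,4S)-3-bromo-4-chloro-4-methylcyclohexyl]-2-[(tert-butyldimethylsilyl)oxy]hex-5-ynoate (C4 epimers)
Conditions: K2CO3, EtOH, 0 → 23 °C
Reagents that add atoms: none
Why: Seyferth–Gilbert homologation with the Ohira–Bestmann reagent; ethanol as solvent keeps the ethyl ester unchanged, the mild carbonate base should leave the equatorial ring halides alone, and epimerisation next to the aldehyde is without consequence.

Step 10
Reactants: 14 ethyl (2S)-4-[(1S,3S,4S)-3-bromo-4-chloro-4-methylcyclohexyl]-2-[(tert-butyldimethylsilyl)oxy]hex-5-ynoate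
Product: 15 ethyl (2S)-4-[(1S,3S,4S)-3-bromo-4-chloro-4-methylcyclohexyl]-2-hydroxyhex-5-ynoate (C4 epimers)
Conditions: HF·pyridine, THF, 0 → 23 °C
Reagents that add atoms: none
Why: Fluoride-mediated desilylation under acidic rather than basic conditions, chosen to leave the tertiary chloride, the secondary bromide, the ester and the alkyne untouched.

Step 11
Reactants: 15 ethyl (2S)-4-[(1S,3S,4S)-3-bromo-4-chloro-4-methylcyclohexyl]-2-hydroxyhex-5-ynoate
Product: 17 ethyl (2R)-2-bromo-4-[(1S,3S,4S)-3-bromo-4-chloro-4-methylcyclohexyl]hex-5-ynoate (C4 epimers), via α-triflate 16 (not isolated)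
Conditions: Tf2O, 2,6-lutidine, CH2Cl2, −78 °C; then n-Bu4NBr (1.05 equiv), −78 → −30 °C
Reagents that add atoms: tetrabutylammonium bromide, CCCC[N+](CCCC)(CCCC)CCCC.[Br-]
Why: SN2 displacement of an α-triflyloxy ester by bromide: the carbonyl-activated, unhindered secondary triflate should react cold with clean inversion, which sets the (R) configuration of C3, while the small excess of bromide and the low temperature limit bromide–bromide exchange.

Step 12
Reactants: 17 ethyl (2R)-2-bromo-4-[(1S,3S,4S)-3-bromo-4-chloro-4-methylcyclohexyl]hex-5-ynoate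
Product: 19 (3R)-3-bromo-5-[(1S,3S,4S)-3-bromo-4-chloro-4-methylcyclohexyl]-2-methylhept-6-yn-2-ol (C5 epimers), via α-bromo methyl ketone 18 (not isolated)
Conditions: MeMgBr (3.5 equiv), CeCl3, THF, −78 °C; AcOH quench at −78 °C
Reagents that add atoms: methylmagnesium bromide, C[Mg]Br
Why: Double Grignard addition to an ester through the methyl ketone: CeCl3 raises carbonyl electrophilicity and suppresses enolisation of the bromo ketone, the cold acidic quench protonates the bromohydrin alkoxide before it can close to the epoxide, and the C3 configuration is not touched.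

Step 13
Reactants: 19 (3R)-3-bromo-5-[(1S,3S,4S)-3-bromo-4-chloro-4-methylcyclohexyl]-2-methylhept-6-yn-2-ol
Product: 21 laucapyranoid A, via exocyclic enol ether 20 (not isolated)
Conditions: Ph3PAuNTf2 (5 mol %), 4 Å MS, CH2Cl2, 23 °C; then Et3N
Reagents that add atoms: none
Why: The silver-free monovalent gold complex Ph3PAuNTf2 coordinates the terminal alkyne, the C2 hydroxyl adds anti to gold at the internal carbon C6 and protodeauration releases the 6-methylideneoxane 20, which the proton shuttled in the cycle converts through the C6 oxocarbenium ion into the C5=C6 enol ether. The closest known reaction type is the gold-catalysed cycloisomerisation (intramolecular hydroalkoxylation) of alkynols to exocyclic enol ethers, together with their acid-mediated isomerisation to the endocyclic isomers. The pyran ring closes in the 6-exo-dig mode by formation of the O1–C6 bond. No stereocentre is created: C5 becomes trigonal, so both C5 epimers of 19 converge, and C3, C1', C3' and C4' are not involved. The step needs attack at the internal alkyne carbon, secured by Markovnikov polarisation of the gold-bound terminal alkyne and the six-atom gem-dimethyl tether, and migration of the double bond into the ring, secured by the greater stability of the tetrasubstituted enol ether. Without silver the tertiary chloride and both bromides should not be ionised, and sieves keep water from hydrolysing the enol ether.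

**Compound list**

1 | (S)-(−)-limonene, (4S)-1-methyl-4-(prop-1-en-2-yl)cyclohex-1-ene | CC1=CC[C@H](CC1)C(C)=C | starting material
2 | (4S)-limonene 1,2-oxide, cis and trans diastereomers | CC1(O2)C2C[C@@H](C(C)=C)CC1 | intermediate
3 | cis-(4S)-limonene 1,2-oxide, (1S,2R,4S)-1,2-epoxy-p-menth-8-ene | C[C@@]1(O2)[C@H]2C[C@@H](C(C)=C)CC1 | intermediate
4 | (1R,2R,5S)-2-bromo-2-methyl-5-(prop-1-en-2-yl)cyclohexan-1-ol | C[C@]1(Br)[C@H](O)C[C@@H](C(C)=C)CC1 | intermediate
5 | (1R,2R,5S)-2-bromo-2-methyl-5-(prop-1-en-2-yl)cyclohexyl chlorosulfite | C[C@]1(Br)[C@H](OS(Cl)=O)C[C@@H](C(C)=C)CC1 | intermediate (not isolated)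
6 | (1S,2S,4S)-2-bromo-1-chloro-1-methyl-4-(prop-1-en-2-yl)cyclohexane | C[C@@]1(Cl)[C@@H](Br)C[C@@H](C(C)=C)CC1 | intermediate
7 | ethyl glyoxylate | CCOC(=O)C=O | starting material
8 | ethyl (2S)-4-[(1S,3S,4S)-3-bromo-4-chloro-4-methylcyclohexyl]-2-hydroxypent-4-enoate | CCOC(=O)[C@@H](O)CC(=C)[C@H]1CC[C@](C)(Cl)[C@@H](Br)C1 | intermediate
9 | ethyl (2S)-4-[(1S,3S,4S)-3-bromo-4-chloro-4-methylcyclohexyl]-2-[(tert-butyldimethylsilyl)oxy]pent-4-enoate | CCOC(=O)[C@@H](O[Si](C)(C)C(C)(C)C)CC(=C)[C@H]1CC[C@](C)(Cl)[C@@H](Br)C1 | intermediate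
10 | ethyl (2S)-5-(9-borabicyclo[3.3.1]nonan-9-yl)-4-[(1S,3S,4S)-3-bromo-4-chloro-4-methylcyclohexyl]-2-[(tert-butyldimethylsilyl)oxy]pentanoate (C4 epimers) | CCOC(=O)[C@@H](O[Si](C)(C)C(C)(C)C)CC(CB1C2CCCC1CCC2)[C@H]1CC[C@](C)(Cl)[C@@H](Br)C1 | intermediate (not isolated)
11 | ethyl (2S)-4-[(1S,3S,4S)-3-bromo-4-chloro-4-methylcyclohexyl]-2-[(tert-butyldimethylsilyl)oxy]-5-hydroxypentanoate (C4 epimers) | CCOC(=O)[C@@H](O[Si](C)(C)C(C)(C)C)CC(CO)[C@H]1CC[C@](C)(Cl)[C@@H](Br)C1 | intermediate
12 | ethyl (2S)-4-[(1S,3S,4S)-3-bromo-4-chloro-4-methylcyclohexyl]-2-[(tert-butyldimethylsilyl)oxy]-5-oxopentanoate (C4 epimers) | CCOC(=O)[C@@H](O[Si](C)(C)C(C)(C)C)CC(C=O)[C@H]1CC[C@](C)(Cl)[C@@H](Br)C1 | intermediate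
13 | dimethyl (1-diazo-2-oxopropyl)phosphonate | CC(=O)C(=[N+]=[N-])P(=O)(OC)OC | starting material
14 | ethyl (2S)-4-[(1S,3S,4S)-3-bromo-4-chloro-4-methylcyclohexyl]-2-[(tert-butyldimethylsilyl)oxy]hex-5-ynoate (C4 epimers) | CCOC(=O)[C@@H](O[Si](C)(C)C(C)(C)C)CC(C#C)[C@H]1CC[C@](C)(Cl)[C@@H](Br)C1 | intermediate
15 | ethyl (2S)-4-[(1S,3S,4S)-3-bromo-4-chloro-4-methylcyclohexyl]-2-hydroxyhex-5-ynoate (C4 epimers) | CCOC(=O)[C@@H](O)CC(C#C)[C@H]1CC[C@](C)(Cl)[C@@H](Br)C1 | intermediate
16 | ethyl (2S)-4-[(1S,3S,4S)-3-bromo-4-chloro-4-methylcyclohexyl]-2-{[(trifluoromethyl)sulfonyl]oxy}hex-5-ynoate (C4 epimers) | CCOC(=O)[C@@H](OS(=O)(=O)C(F)(F)F)CC(C#C)[C@H]1CC[C@](C)(Cl)[C@@H](Br)C1 | intermediate (not isolated)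
17 | ethyl (2R)-2-bromo-4-[(1S,3S,4S)-3-bromo-4-chloro-4-methylcyclohexyl]hex-5-ynoate (C4 epimers) | CCOC(=O)[C@H](Br)CC(C#C)[C@H]1CC[C@](C)(Cl)[C@@H](Br)C1 | intermediate
18 | (3R)-3-bromo-5-[(1S,3S,4S)-3-bromo-4-chloro-4-methylcyclohexyl]hept-6-yn-2-one (C5 epimers) | CC(=O)[C@H](Br)CC(C#C)[C@H]1CC[C@](C)(Cl)[C@@H](Br)C1 | intermediate (not isolated)
19 | (3R)-3-bromo-5-[(1S,3S,4S)-3-bromo-4-chloro-4-methylcyclohexyl]-2-methylhept-6-yn-2-ol (C5 epimers) | CC(C)(O)[C@H](Br)CC(C#C)[C@H]1CC[C@](C)(Cl)[C@@H](Br)C1 | intermediate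
20 | (3R)-3-bromo-5-[(1S,3S,4S)-3-bromo-4-chloro-4-methylcyclohexyl]-2,2-dimethyl-6-methylideneoxane (C5 epimers) | C=C1C([C@H]2CC[C@](C)(Cl)[C@@H](Br)C2)C[C@@H](Br)C(C)(C)O1 | intermediate (not isolated)
21 | laucapyranoid A, (3R)-3-bromo-5-[(1S,3S,4S)-3-bromo-4-chloro-4-methylcyclohexyl]-2,2,6-trimethyl-3,4-dihydro-2H-pyran | CC1=C([C@H]2CC[C@](C)(Cl)[C@@H](Br)C2)C[C@@H](Br)C(C)(C)O1 | target

**Step count and risks**

Total step count: 13. Longest linear sequence: 13 steps, from 1 to 21.

Steps most likely to fail: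

1. Step 4. The bromonium ion may be captured by chloride at the secondary carbon (giving the diaxial 1-bromo-2-chloro isomer), may pass Br+ on to the isopropenyl group of a second molecule, or the tertiary bromide may eliminate. Fallback, from 4 back to 6: the hydroxyl of 4 is mesylated (MsCl, Et3N, CH2Cl2, 0 °C) to (1R,2R,5S)-2-bromo-2-methyl-5-(prop-1-en-2-yl)cyclohexyl methanesulfonate F1. Buffered solvolysis (NaHCO3, acetone/H2O, 40 °C) should ionise it with the same bromine participation, but water, present as co-solvent, should now open the bromonium ion at the tertiary carbon as in any Markovnikov bromohydrin synthesis, to give the diequatorial bromohydrin (1S,2S,4S)-2-bromo-1-methyl-4-(prop-1-en-2-yl)cyclohexan-1-ol F2. Exchange of the tertiary hydroxyl of F2 for chloride (HCl in Et2O, CH2Cl2, −40 °C, short contact) should then proceed with retention through the same bridged ion and return to 6.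

2. Step 12. The bromo ketone intermediate may enolise (erosion of the C3 configuration), bromine–magnesium exchange may occur, or the bromohydrin alkoxide may close to the epoxide. Fallback, from 15 back to 19, in which methyl addition precedes C–Br bond formation so that no α-bromo carbonyl compound meets an organometallic: 15 with excess MeMgBr (THF, 0 °C) should give (3S)-5-[(1S,3S,4S)-3-bromo-4-chloro-4-methylcyclohexyl]-2-methylhept-6-yne-2,3-diol F3. SO2Cl2 and Et3N (CH2Cl2, −78 °C) should convert F3 into the cyclic sulfate (5S)-5-{2-[(1S,3S,4S)-3-bromo-4-chloro-4-methylcyclohexyl]but-3-yn-1-yl}-4,4-dimethyl-1,3,2-dioxathiolane 2,2-dioxide F4. LiBr (THF, 23 °C) should open F4 at the secondary carbon with inversion, as nucleophiles do with trisubstituted cyclic sulfates, to give lithium (3R)-3-bromo-5-[(1S,3S,4S)-3-bromo-4-chloro-4-methylcyclohexyl]-2-methylhept-6-yn-2-yl sulfate F5. Catalytic H2SO4 in wet THF should hydrolyse the tertiary sulfate monoester to 19.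

3. Step 13. The hindered tertiary hydroxyl may add sluggishly, the double bond may fail to move fully into the ring, or adventitious water may hydrolyse the enol ether on the acidic catalyst. Fallback, from 19 back to 21, in which ring closure and alkene formation are separated: the alkyne is hydrated on purpose (Ph3PAuNTf2 cat., wet 1,4-dioxane, 23 °C) to the δ-hydroxy methyl ketone (5R)-5-bromo-3-[(1S,3S,4S)-3-bromo-4-chloro-4-methylcyclohexyl]-6-hydroxy-6-methylheptan-2-one F6, which equilibrates with its cyclic hemiketal. Cyclodehydration of F6 (PPTS cat., 4 Å MS, benzene, 60 °C) should give the thermodynamically preferred tetrasubstituted enol ether 21.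

**Further compounds**

F1 | step 4 | (1R,2R,5S)-2-bromo-2-methyl-5-(prop-1-en-2-yl)cyclohexyl methanesulfonate | C[C@]1(Br)[C@H](OS(C)(=O)=O)C[C@@H](C(C)=C)CC1
F2 | step 4 | (1S,2S,4S)-2-bromo-1-methyl-4-(prop-1-en-2-yl)cyclohexan-1-ol | C[C@@]1(O)[C@@H](Br)C[C@@H](C(C)=C)CC1
F3 | step 12 | (3S)-5-[(1S,3S,4S)-3-bromo-4-chloro-4-methylcyclohexyl]-2-methylhept-6-yne-2,3-diol (C5 epimers) | CC(C)(O)[C@@H](O)CC(C#C)[C@H]1CC[C@](C)(Cl)[C@@H](Br)C1
F4 | step 12 | (5S)-5-{2-[(1S,3S,4S)-3-bromo-4-chloro-4-methylcyclohexyl]but-3-yn-1-yl}-4,4-dimethyl-1,3,2-dioxathiolane 2,2-dioxide | CC1(C)OS(=O)(=O)O[C@H]1CC(C#C)[C@H]2CC[C@](C)(Cl)[C@@H](Br)C2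
F5 | step 12 | lithium (3R)-3-bromo-5-[(1S,3S,4S)-3-bromo-4-chloro-4-methylcyclohexyl]-2-methylhept-6-yn-2-yl sulfate | [Li+].CC(C)(OS(=O)(=O)[O-])[C@H](Br)CC(C#C)[C@H]1CC[C@](C)(Cl)[C@@H](Br)C1
F6 | step 13 | (5R)-5-bromo-3-[(1S,3S,4S)-3-bromo-4-chloro-4-methylcyclohexyl]-6-hydroxy-6-methylheptan-2-one (C3 epimers) | CC(=O)C(C[C@@H](Br)C(C)(C)O)[C@H]1CC[C@](C)(Cl)[C@@H](Br)C1
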